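**Assumptions:** the SMILES is taken as the natural (5S,8S,9R,10S) series (terpenoid numbering: C4 carries the exocyclic methylene, C5 the angular methyl, C8 is CHMe, C9 is the quaternary carbon, C10 the ring-fusion CH). Commercial isopropenylmagnesium bromide solution is counted as a starting material.

## Retrosynthetic overview

1. Target 12 ⇐ aryl bromide 11 (Pd methoxycarbonylation) ⇐ decalone 10 (Wittig methylenation at C4).
2. Key step: 10 ⇐ 9. Ring B and the C8–C9 bond are formed by an Fe–H hydrogen-atom-transfer-triggered 6-exo radical cyclisation of the tertiary C9 radical onto a ketone N-tosylhydrazone, with traceless loss of Ts and N2. This sets C9 and C8; the trans ring fusion is already fixed.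
3. The arylmethyl group comes from an aromatic Claisen rearrangement of a 4-bromophenyl 2-substituted-allyl ether (8 ⇐ 7), made by ene-chlorination of an isopropenyl group and etherification.
4. Ring A stereocentres (C10, C5) come from a Cu-catalysed asymmetric conjugate addition to 2-methylcyclohexenone with Michael trapping of the enolate (4 ⇐ 1 + 2 + 3).
5. Ring order: ring A is purchased; ring B is closed last, by the radical step.

## Route

**Step 1**
Reactants: 1, 2-methylcyclohex-2-en-1-one; 2, isopropenylmagnesium bromide; 3, methyl vinyl ketone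
Product: 4, (2S,3S)-2-methyl-2-(3-oxobutyl)-3-(prop-1-en-2-yl)cyclohexan-1-one
Conditions: 2 (1.3 equiv), Cu(OTf)2 (3 mol%), chiral imidazolinium/NHC ligand (4 mol%), Et2O, −30 °C; then 3 (1.2 equiv), −78 °C; cold aq. NH4Cl quench
Reagents that add atoms: none (all carbon comes from 1, 2 and 3)
Why: Cu-catalysed asymmetric conjugate addition of the Grignard reagent to the α-substituted enone sets C10 (ligand antipode chosen for 3S), and the magnesium enolate is trapped by Michael addition to 3 anti to the new isopropenyl group, giving quaternary C5 with the oxobutyl chain trans to isopropenyl (asymmetric conjugate addition/enolate trapping; the alkenyl Grignard and enone trap are scope extensions).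

**Step 2**
Reactants: 4
Product: 5, (2S,3R)-3-(3-chloroprop-1-en-2-yl)-2-methyl-2-(3-oxobutyl)cyclohexan-1-one
Conditions: Ca(OCl)2, solid CO2, CH2Cl2/H2O, 0 °C
Reagents that add atoms: calcium hypochlorite, [Ca+2].[O-]Cl.[O-]Cl
Why: HOCl ene-type allylic chlorination of the only nucleophilic (1,1-disubstituted) alkene shifts the double bond into the former methyl group; the ketones are inert and no stereocentre is touched (the descriptor changes only through CIP priorities).

**Step 3**
Reactants: 5; 6, 4-bromophenol
Product: 7, (2S,3S)-3-[3-(4-bromophenoxy)prop-1-en-2-yl]-2-methyl-2-(3-oxobutyl)cyclohexan-1-one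
Conditions: K2CO3, NaI (cat.), DMF, rt
Reagents that add atoms: none (6 is a numbered reactant)
Why: Williamson etherification of a primary allylic chloride by the phenoxide (SN2 and SN2′ give the same product); the weak base leaves the diketone intact.

**Step 4**
Reactants: 7
Product: 8, (2S,3S)-3-[3-(5-bromo-2-hydroxyphenyl)prop-1-en-2-yl]-2-methyl-2-(3-oxobutyl)cyclohexan-1-one
Conditions: PhNEt2, 185 °C, sealed tube
Reagents that add atoms: none
Why: Aromatic Claisen [3,3] rearrangement (para position blocked by Br, both ortho positions equivalent) moves the arene onto the allyl CH2 terminus and regenerates the 1,1-disubstituted alkene, now carrying the ArCH2 group.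

**Step 5**
Reactants: 8
Product: 9, N′-{4-[(1S,6S)-6-[3-(5-bromo-2-hydroxyphenyl)prop-1-en-2-yl]-1-methyl-2-oxocyclohexyl]butan-2-ylidene}-4-methylbenzenesulfonohydrazide (E/Z mixture at C=N)
Conditions: TsNHNH2 (1.05 equiv), MeOH, rt
Reagents that add atoms: p-toluenesulfonyl hydrazide, Cc1ccc(cc1)S(=O)(=O)NN
Why: Hydrazone condensation is selective for the unhindered methyl ketone over the ring ketone flanked by the quaternary carbon.

**Step 6 (key step)**
Reactants: 9
Product: 10, (4aS,5R,6S,8aS)-5-[(5-bromo-2-hydroxyphenyl)methyl]-5,6,8a-trimethyl-3,4,4a,5,6,7,8,8a-octahydronaphthalen-1(2H)-one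
Conditions: Fe(acac)3 (1 equiv), PhSiH3 (3 equiv), EtOH/THF, 60 °C; then NaOAc, MeOH, 65 °C (−TsH, −N2)
Reagents that add atoms: none (hydrogen only)
Why: Proposed new method: Fe–H hydrogen-atom transfer to the 1,1-disubstituted alkene gives the tertiary C9 radical (the new CH3 becomes the C9 methyl), which closes ring B by fast 6-exo addition to the hydrazone carbon through a chair transition state on the trans-diequatorial ring-A scaffold, where A(1,3) strain is expected to put the small methyl in the crowded pseudo-axial site syn to the angular methyl and the arylmethyl pseudo-equatorial (9R); the resulting N-sulfonylhydrazine then loses sulfinate and N2, and the C8 radical/diazene should take hydrogen axially to leave the equatorial methyl (8S); closest known reactions are Fe-mediated HAT alkene–hydrazone radical cyclisations and traceless HAT olefin hydromethylation through sulfonylhydrazones.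

**Step 7**
Reactants: 10
Product: 11, 4-bromo-2-{[(1R,2S,4aS,8aS)-1,2,4a-trimethyl-5-methylidenedecahydronaphthalen-1-yl]methyl}phenol
Conditions: Ph3PCH3Br / KOtBu (5 equiv each), toluene, 90 °C
Reagents that add atoms: methyltriphenylphosphonium bromide, C[P+](c1ccccc1)(c1ccccc1)c1ccccc1.[Br-]
Why: Wittig methylenation of the hindered C4 ketone with excess ylide (one equivalent is consumed forming the inert phenoxide); the only α-stereocentre is quaternary, so nothing epimerises.

**Step 8**
Reactants: 11
Product: 12, dictyoceratin C, methyl 4-hydroxy-3-{[(1R,2S,4aS,8aS)-1,2,4a-trimethyl-5-methylidenedecahydronaphthalen-1-yl]methyl}benzoate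
Conditions: Pd(OAc)2 (5 mol%), Xantphos (10 mol%), CO (1 atm), Et3N, MeOH/DMF, 80 °C
Reagents that add atoms: carbon monoxide, [C-]#[O+]; methanol, CO
Why: Pd-catalysed methoxycarbonylation of the aryl bromide (oxidative addition, CO insertion, methanolysis); the free phenol and the exocyclic alkene are tolerated under basic, hydride-free conditions.

## Compound list

1 | 2-methylcyclohex-2-en-1-one | CC1=CCCCC1=O | starting material
2 | isopropenylmagnesium bromide | CC(=C)[Mg]Br | starting material
3 | methyl vinyl ketone (but-3-en-2-one) | CC(=O)C=C | starting material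
4 | (2S,3S)-2-methyl-2-(3-oxobutyl)-3-(prop-1-en-2-yl)cyclohexan-1-one | O=C1CCC[C@@H](C(C)=C)[C@]1(C)CCC(C)=O | intermediate
5 | (2S,3R)-3-(3-chloroprop-1-en-2-yl)-2-methyl-2-(3-oxobutyl)cyclohexan-1-one | O=C1CCC[C@@H](C(=C)CCl)[C@]1(C)CCC(C)=O | intermediate
6 | 4-bromophenol | Oc1ccc(Br)cc1 | starting material
7 | (2S,3S)-3-[3-(4-bromophenoxy)prop-1-en-2-yl]-2-methyl-2-(3-oxobutyl)cyclohexan-1-one | O=C1CCC[C@@H](C(=C)COc2ccc(Br)cc2)[C@]1(C)CCC(C)=O | intermediate
8 | (2S,3S)-3-[3-(5-bromo-2-hydroxyphenyl)prop-1-en-2-yl]-2-methyl-2-(3-oxobutyl)cyclohexan-1-one | O=C1CCC[C@@H](C(=C)Cc2cc(Br)ccc2O)[C@]1(C)CCC(C)=O | intermediate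
9 | N-tosylhydrazone of 8 at the side-chain methyl ketone (E/Z mixture) | O=C1CCC[C@@H](C(=C)Cc2cc(Br)ccc2O)[C@]1(C)CCC(C)=NNS(=O)(=O)c3ccc(C)cc3 | intermediate
10 | (4aS,5R,6S,8aS)-5-[(5-bromo-2-hydroxyphenyl)methyl]-5,6,8a-trimethyl-octahydronaphthalen-1(2H)-one | O=C1CCC[C@H]2[C@](C)(Cc3cc(Br)ccc3O)[C@@H](C)CC[C@]12C | intermediate
11 | 4-bromo-2-{[(1R,2S,4aS,8aS)-1,2,4a-trimethyl-5-methylidenedecahydronaphthalen-1-yl]methyl}phenol | C=C1CCC[C@H]2[C@](C)(Cc3cc(Br)ccc3O)[C@@H](C)CC[C@]12C | intermediate
12 | dictyoceratin C, methyl 4-hydroxy-3-{[(1R,2S,4aS,8aS)-1,2,4a-trimethyl-5-methylidenedecahydronaphthalen-1-yl]methyl}benzoate | C=C1CCC[C@H]2[C@](C)(Cc3cc(C(=O)OC)ccc3O)[C@@H](C)CC[C@]12C | target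

## Step count and risks

Total steps: 8. Longest linear sequence: 8 (fully linear).

Steps most likely to fail:

1. **Step 6 (radical ring closure).** The C–C bond joins two congested carbons, and the C9 (Me versus CH2Ar) and C8 selectivities rest on modest conformational preferences; simple alkene reduction may compete. Fallback: invert the order of events. Close ring B without the arene, as the 8β-methyl-9-methylidene decalone (reductive enyne cyclisation of the C10-ethynyl/C5-butenyl analogue of 4), then create C9 last by Mn/Ni-catalysed HAT hydrobenzylation with a protected 5-bromo-2-hydroxybenzyl bromide, where the angular methyl blocks the β-face of the ring radical.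

2. **Step 1 (asymmetric conjugate addition with Michael trap).** The ee with an alkenyl Grignard is uncertain, and the magnesium enolate may give polymer or Robinson-type aldol with methyl vinyl ketone. Fallback: decouple the two bond formations. Use Rh(I)/chiral-diene-catalysed 1,4-addition of potassium isopropenyltrifluoroborate (or Cu addition with TMSCl trapping) to isolate the silyl enol ether, then a separate Lewis-acid Mukaiyama–Michael addition to 3.

3. **Step 4 (Claisen with the free 1,5-diketone).** Thermal aldol cyclodehydration or retro-Michael of the oxobutyl chain, or cyclisation of the product phenol onto the alkene, may occur at 185 °C. Fallback: carry the ketone masked. Trap the step-1 enolate with 4-iodobut-1-ene instead of 3, take the inert butenyl chain through steps 2–4, and unveil the methyl ketone by Tsuji–Wacker oxidation just before hydrazone formation (one extra step).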